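In the summer flask, the leftover to watch is the fraction of starting material not yet turned into product, 20.0% of the charge at 40.0 h.

| setting | summer | winter | flask |
|---|---|---|---|
| starting material | 0.10 M | 0.10 M | 0.10 M |
| free enzyme | 0.0012 mol% | 0.0012 mol% | 0.0012 mol% |
| temperature | 20 °C | 26 °C | 20 °C |
| remark | the very flask that is asked about, followed so far | run made earlier |  |
| time |  |  | 2.5 d |

- summer (time / h: product / %): 5.00: 31; 12.0: 57; 25.0: 74; 40.0: 80
- winter (time / h: product / %): 5.00: 37; 12.0: 57; 25.0: 66; 40.0: 66

(readings scatter by 1.5 percentage points)

- ochre: at 2.5 d raise the temperature by 10 K, then wait 20 h
- violet: change nothing and wait 20 h more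
- blue: at 2.5 d take out 90% of the product then present, then wait 20 h
- green: at 2.5 d add free enzyme, 50.0% of the amount charged, then wait 20 h

- what is taken out of product is counted as made
- the analysis behind the earlier runs scatters by 1.5 percentage points, standard deviation
- what may be going on: starting material + free enzyme -> product + free enzyme; free enzyme -> spent catalyst; free enzyme -> unfolded enzyme
- additions bring no volume worth counting

1. product, in percent of the starting material first charged, at 2.5 d
2. the remedy with the largest gain of product, or "none" below 2 percentage points (ochre / violet / blue / green / none)
3. product present, with what was taken out counted in, in percent of the starting material first charged, after ochre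
4. product present, with what was taken out counted in, in percent of the starting material first charged, after violet

The bench rule says that a leftover shrinks by a constant factor per hour, so minus its logarithm, which we call spent reach, grows in a straight line. The first summer reading gives a slope of 0.0742 h⁻¹, and that slope would leave 1.17% at 2.5 d. But the last two readings give 0.0175 h⁻¹, so the slope has dropped by a factor of 4.24, and the rule stops working here.

We read the drop as loss of working free enzyme. The slope between the two earlier readings, 0.0387 h⁻¹, gives a decay constant of 0.0567 h⁻¹. Summing the decaying slope to its end gives the reach, the total spent reach that one charge of free enzyme can buy: 1.61 already spent plus 0.201 to come, or 1.81. This is a reading and carries the scatter. The winter plateau gives 1.08, smaller, so warming shrinks the reach.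

Our reckoning for 2.5 d spends 1.75, which is 82.6% product. With 0.678 of any remaining reach spent in 20 h, violet gains 0.75 percentage points. We give blue the same. Ochre, with the remaining reach cut by the winter ratio, gains 0.66 points. Green brings new reach and gains 8.4 points.

The forecast, holding that “the plateau comes from enzyme death”, gave 84.7% (82.5% to 87%), 85.7% after ochre, 86.2% after violet and green as best, and its first figure lies above ours.

The flask gives 83.5%, then 84.1% after ochre and 84.3% after violet, and green wins with 9 points against 1.6 points for blue.

    starting material + free enzyme → product + free enzyme, rate k1*[starting material]*[free enzyme]/(1 + ([starting material]/Km1) + ([product]/Kp1)) (26.0 mM, 47.0 mM, k = 5600 M⁻¹ min⁻¹, Ea = 47.0 kJ mol⁻¹)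
    free enzyme → spent catalyst (k = 8.90 × 10⁻⁴ min⁻¹, Ea = 99.0 kJ mol⁻¹)
    free enzyme → unfolded enzyme (k = 2.60 × 10⁻⁵ min⁻¹, Ea = 192 kJ mol⁻¹)
    (constants at 20 °C)

The stall in this flask comes from the passing of free enzyme into spent catalyst acting together with the brake by product in the rate law: without the first, product at 2.50 d stands at 99.9%, and without the second at 96.5%. Left until 25.0 d, the flask reaches 84.7%, a spent reach of 1.88 against our 1.81. Multiplied by the ratio of the charges, our reach gives the neighbour flask with 0.003 mol% free enzyme a leftover of 1.08%, but at 2.50 d that flask holds 0.61% starting material, so it has spent more than the multiplied reach, 5.10 against 4.53.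

The readings are simulated on assumed constants, and the scatter is random.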